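Atoms are labelled by their position in the target SMILES. On the cyclohexane ring the quaternary carbon C8 and its neighbour C10, which carries the two-carbon tether, lie between the ether carbon C34 and the tertiary carbinol C29; read as a ketone, C29 makes C10 the α- and C8 the β-carbon of a cyclohexenone. The route therefore cuts C7–C8 and C10–C11: in one flask a homoprenyl copper reagent adds to C8 opposite the C34 silyloxy group and the regiodefined enolate is alkylated with tert-butyl bromoacetate. The precursor is (R)-4-silyloxy-3-methylcyclohex-2-enone. The oxepane then closes by epoxide opening, and C12 is joined to a linalool-derived hydroazulenone.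

Key step: step 7

Remark: 1,4-dioxaspiro[4.5]dec-6-en-8-one and (R)-linalool of high enantiomeric purity are taken as commercial.

Step 1
Reactants: 1 1,4-dioxaspiro[4.5]dec-6-en-8-one
Product: 2 7-iodo-1,4-dioxaspiro[4.5]dec-6-en-8-one
Conditions: I2 (1.5 equiv), pyridine–CH2Cl2 (1:1), 0 → 25 °C
Reagents that add atoms: iodine, II
Why: α-Iodination of the enone by conjugate addition of pyridine, iodination of the enolate and elimination should place iodine only on C7, the carbon that later carries the C9 methyl.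

Step 2
Reactants: 2 7-iodo-1,4-dioxaspiro[4.5]dec-6-en-8-one
Product: 3 (8R)-7-iodo-1,4-dioxaspiro[4.5]dec-6-en-8-ol
Conditions: (S)-2-methyl-CBS-oxazaborolidine (0.2 equiv), BH3·SMe2 (0.7 equiv), THF, −20 °C; MeOH
Reagents that add atoms: none
Why: Corey–Bakshi–Shibata reduction, in which the iodoalkenyl arm acts as the large substituent, so the (S)-catalyst should deliver hydride to the face that gives the (8R)-carbinol, the future C34.

Step 3
Reactants: 3 (8R)-7-iodo-1,4-dioxaspiro[4.5]dec-6-en-8-ol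
Product: 4 tert-butyl{[(8R)-7-iodo-1,4-dioxaspiro[4.5]dec-6-en-8-yl]oxy}dimethylsilane
Conditions: t-BuMe2SiCl, imidazole, DMF, 25 °C
Reagents that add atoms: tert-butyldimethylsilyl chloride, CC(C)(C)[Si](C)(C)Cl
Why: Silyl ether formation on a secondary allylic alcohol, giving the bulky group that later steers the copper reagent.

Step 4
Reactants: 4 tert-butyl{[(8R)-7-iodo-1,4-dioxaspiro[4.5]dec-6-en-8-yl]oxy}dimethylsilane
Product: 5 tert-butyldimethyl{[(8R)-7-methyl-1,4-dioxaspiro[4.5]dec-6-en-8-yl]oxy}silane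
Conditions: MeZnCl (2 equiv), Pd(PPh3)4 (5 mol %), THF, 50 °C
Reagents that add atoms: methylzinc chloride, C[Zn]Cl
Why: Negishi cross-coupling of the alkenyl iodide installs the C9 methyl at a position fixed by the iodide, so no regiochemical question arises.

Step 5
Reactants: 5 tert-butyldimethyl{[(8R)-7-methyl-1,4-dioxaspiro[4.5]dec-6-en-8-yl]oxy}silane
Product: 6 (4R)-4-(tert-butyldimethylsilyloxy)-3-methylcyclohex-2-en-1-one
Conditions: pyridinium p-toluenesulfonate (0.2 equiv), acetone–H2O (9:1), 50 °C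
Reagents that add atoms: water, O
Why: Acid-catalysed ketal hydrolysis unmasks the ketone in conjugation with the alkene, and the silyl ether should survive the mild acid.

Step 6
Reactants: 7 5-bromo-2-methylpent-2-ene
Product: 8 (4-methylpent-3-en-1-yl)magnesium bromide
Conditions: Mg turnings (I2 crystal), THF, 25 → 40 °C
Reagents that add atoms: magnesium, [Mg]
Why: Grignard formation by insertion of magnesium into the primary C–Br bond gives a stable homoallylic reagent, used as its THF solution.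

Step 7
Reactants: 6 (4R)-4-(tert-butyldimethylsilyloxy)-3-methylcyclohex-2-en-1-one; 8 (4-methylpent-3-en-1-yl)magnesium bromide; 9 tert-butyl bromoacetate
Product: 12 tert-butyl 2-[(1R,2R,3R)-3-(tert-butyldimethylsilyloxy)-2-methyl-2-(4-methylpent-3-en-1-yl)-6-oxocyclohexyl]acetate, via silyl enol ether 10 (not isolated), via lithium enolate 11 (not isolated)
Conditions: 8 (1.5 equiv), CuI·2LiCl (10 mol %), Me3SiCl (2 equiv), THF, −78 → −40 °C; Et3N, pentane, filter, concentrate; MeLi (1.05 equiv), THF, 0 °C; 9 (1.5 equiv), DMPU, −78 → −20 °C; then DBU, toluene, 25 °C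
Reagents that add atoms: chlorotrimethylsilane, C[Si](C)(C)Cl (silicon kept only in 10); methyllithium, [Li]C (lithium kept only in 11)
Why: Copper-catalysed conjugate addition of 8, accelerated by Me3SiCl, transfers the homoprenyl group to C8 and traps the enolate as the regiodefined silyl enol ether 10; MeLi then cleaves the O–Si bond to the lithium enolate 11, whose double bond is fixed at C10=C29, and SN2 alkylation by the activated bromide 9 forms C10–C11. The closest known reaction type is the three-component conjugate addition–enolate alkylation of 4-silyloxycycloalkenones, here run through silyl trapping and enolate regeneration because neither a silyl nor a boron enolate alkylates directly. No ring is closed. C8 is set by the C34 silyloxy group, which sits pseudoaxial to avoid allylic strain with the C9 methyl, so that the reagent enters from the opposite face (anti, trans-diaxial addition). C10 is set under thermodynamic control: DBU equilibrates the α-centre to the isomer with the CH2CO2t-Bu group equatorial and trans to the new chain, all three large substituents being equatorial. The step needs face selectivity at C8 and alkylation at C10 rather than C32; the first comes from the silyloxy group, the second from regiospecific enolate generation out of 10 and fast capture by the reactive halide in THF–DMPU.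

Step 8
Reactants: 12 tert-butyl 2-[(1R,2R,3R)-3-(tert-butyldimethylsilyloxy)-2-methyl-2-(4-methylpent-3-en-1-yl)-6-oxocyclohexyl]acetate
Product: 13 tert-butyl 2-[(1R,2R,3R)-3-hydroxy-2-methyl-2-(4-methylpent-3-en-1-yl)-6-oxocyclohexyl]acetate
Conditions: Bu4NF (1.2 equiv), AcOH (1.2 equiv), THF, 0 → 25 °C
Reagents that add atoms: none
Why: Buffered fluoride desilylation frees the C34 hydroxyl before any epoxide exists, so that an alkoxide is never generated next to an epoxide and the α-centre C10 is not exposed to strong base.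

Step 9
Reactants: 13 tert-butyl 2-[(1R,2R,3R)-3-hydroxy-2-methyl-2-(4-methylpent-3-en-1-yl)-6-oxocyclohexyl]acetate
Product: 15 tert-butyl 2-[(3R,5aR,6R,9aR)-3-hydroxy-2,2,5a-trimethyl-7-oxodecahydro-1-benzoxepin-6-yl]acetate, via hydroxy epoxide 14 (not isolated)
Conditions: Shi ketone (D-fructose-derived, 30 mol %), Oxone (2KHSO5·KHSO4·K2SO4), K2CO3, Bu4NHSO4, MeCN–(MeO)2CH2–aq. Na2B4O7 buffer, 0 °C; then BF3·OEt2 (0.2 equiv), CH2Cl2, −78 °C
Reagents that add atoms: potassium peroxymonosulfate (active part of Oxone), [K+].[O-]S(=O)(=O)OO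
Why: Shi asymmetric epoxidation should give the (R)-epoxide at C5 by reagent control (spiro transition state on the trisubstituted alkene), and Lewis-acid activation at low temperature then opens the epoxide at its tertiary carbon C36 in an SN1-like 7-endo hydroxy-epoxide cyclisation by the equatorial C34 hydroxyl, which keeps the C5 configuration and gives the trans-fused oxepane.

Step 10
Reactants: 15 tert-butyl 2-[(3R,5aR,6R,9aR)-3-hydroxy-2,2,5a-trimethyl-7-oxodecahydro-1-benzoxepin-6-yl]acetate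
Product: 16 tert-butyl 2-[(3R,5aR,6R,9aR)-3-(tert-butyldimethylsilyloxy)-2,2,5a-trimethyl-7-oxodecahydro-1-benzoxepin-6-yl]acetate
Conditions: t-BuMe2SiOTf (1.3 equiv), 2,6-lutidine, CH2Cl2, −78 → −20 °C
Reagents that add atoms: tert-butyldimethylsilyl trifluoromethanesulfonate, CC(C)(C)[Si](C)(C)OS(=O)(=O)C(F)(F)F
Why: Silyl triflate silylation of the hindered secondary C5 alcohol at low temperature, where the tert-butyl ester and the ketone should be left alone.

Step 11
Reactants: 16 tert-butyl 2-[(3R,5aR,6R,9aR)-3-(tert-butyldimethylsilyloxy)-2,2,5a-trimethyl-7-oxodecahydro-1-benzoxepin-6-yl]acetate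
Product: 18 tert-butyl 2-[(3R,5aR,6R,7S,9aR)-3-(tert-butyldimethylsilyloxy)-2,2,5a,7-tetramethyl-7-(triethylsilyloxy)decahydro-1-benzoxepin-6-yl]acetate, via dichlorocerium alkoxide 17 (not isolated)
Conditions: MeLi (3 equiv), CeCl3 (anhydrous, 3 equiv), THF, −78 °C; then Et3SiOTf (4 equiv), −78 → 0 °C
Reagents that add atoms: methyllithium, [Li]C; cerium trichloride, Cl[Ce](Cl)Cl (cerium kept only in 17); triethylsilyl trifluoromethanesulfonate, CC[Si](CC)(CC)OS(=O)(=O)C(F)(F)F
Why: Organocerium 1,2-addition should attack the C29 ketone along the equatorial path because the axial C9 methyl blocks the axial one, giving the axial alkoxide (C29 S) with an equatorial methyl, and silylation in the flask stops that alkoxide from lactonising onto the C12 ester, which the organocerium does not touch at −78 °C.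

Step 12
Reactants: 18 tert-butyl 2-[(3R,5aR,6R,7S,9aR)-3-(tert-butyldimethylsilyloxy)-2,2,5a,7-tetramethyl-7-(triethylsilyloxy)decahydro-1-benzoxepin-6-yl]acetate
Product: 19 2-[(3R,5aR,6R,7S,9aR)-3-(tert-butyldimethylsilyloxy)-2,2,5a,7-tetramethyl-7-(triethylsilyloxy)decahydro-1-benzoxepin-6-yl]ethan-1-ol
Conditions: LiAlH4, THF, 0 °C
Reagents that add atoms: none
Why: Hydride reduction of the ester to the primary alcohol, with silyl ethers and the cyclic ether inert to LiAlH4 at 0 °C.

Step 13
Reactants: 19 2-[(3R,5aR,6R,7S,9aR)-3-(tert-butyldimethylsilyloxy)-2,2,5a,7-tetramethyl-7-(triethylsilyloxy)decahydro-1-benzoxepin-6-yl]ethan-1-ol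
Product: 20 tert-butyl{[(3R,5aR,6R,7S,9aR)-6-(2-iodoethyl)-2,2,5a,7-tetramethyl-7-(triethylsilyloxy)decahydro-1-benzoxepin-3-yl]oxy}dimethylsilane
Conditions: I2, PPh3, imidazole, CH2Cl2, 0 → 25 °C
Reagents that add atoms: iodine, II
Why: Appel iodination converts the primary alcohol into the iodide by SN2 displacement of the alkoxyphosphonium ion, and the silylated C29 oxygen cannot close a tetrahydrofuran onto C12.

Step 14
Reactants: 21 (R)-linalool
Product: 22 (1R)-1-methylcyclopent-2-en-1-ol
Conditions: second-generation Grubbs catalyst RuCl2(=CHPh)(H2IMes)(PCy3) (1 mol %), CH2Cl2, 25 → 40 °C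
Reagents that add atoms: none
Why: Ring-closing metathesis of the 1,6-diene, driven by loss of isobutene, leaves the tertiary carbinol centre (future C23) untouched.

Step 15
Reactants: 22 (1R)-1-methylcyclopent-2-en-1-ol
Product: 23 (1S,2R,5S)-2-methyl-6-oxabicyclo[3.1.0]hexan-2-ol
Conditions: VO(acac)2 (2 mol %), t-BuOOH, CH2Cl2, 0 → 25 °C
Reagents that add atoms: tert-butyl hydroperoxide, CC(C)(C)OO
Why: Hydroxyl-directed vanadium-catalysed epoxidation delivers oxygen from the vanadate ester to the alkene face syn to the hydroxyl, giving the cis-epoxy alcohol.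

Step 16
Reactants: 23 (1S,2R,5S)-2-methyl-6-oxabicyclo[3.1.0]hexan-2-ol
Product: 24 triethyl{[(1S,2R,5S)-2-methyl-6-oxabicyclo[3.1.0]hexan-2-yl]oxy}silane
Conditions: Et3SiOTf (1.2 equiv), 2,6-lutidine, CH2Cl2, −78 °C
Reagents that add atoms: triethylsilyl trifluoromethanesulfonate, CC[Si](CC)(CC)OS(=O)(=O)C(F)(F)F
Why: Silylation of the tertiary alcohol removes the acidic proton and adds bulk next to C19, which helps the regiochemistry of the next step.

Step 17
Reactants: 24 triethyl{[(1S,2R,5S)-2-methyl-6-oxabicyclo[3.1.0]hexan-2-yl]oxy}silane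
Product: 25 2-[(1S,2S,3R)-2-hydroxy-3-methyl-3-(triethylsilyloxy)cyclopentyl]-2-methylpropanenitrile
Conditions: i-PrCN (3 equiv), LiN(i-Pr)2 (3 equiv), THF, −78 → 0 °C; then 24, 0 → 50 °C
Reagents that add atoms: isobutyronitrile, CC(C)C#N
Why: SN2 epoxide opening by the nitrile-stabilised tertiary carbanion should occur at C20, the epoxide carbon remote from the fully substituted C23, anti to the epoxide oxygen, which sets C20 with the CMe2CN group trans to both oxygens and creates quaternary C26.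

Step 18
Reactants: 25 2-[(1S,2S,3R)-2-hydroxy-3-methyl-3-(triethylsilyloxy)cyclopentyl]-2-methylpropanenitrile
Product: 26 2-methyl-2-[(1S,3R)-3-methyl-2-oxo-3-(triethylsilyloxy)cyclopentyl]propanenitrile
Conditions: Dess–Martin periodinane, NaHCO3, CH2Cl2, 25 °C
Reagents that add atoms: none
Why: Dess–Martin oxidation of the secondary alcohol under buffered, non-basic conditions keeps the epimerisable C20 centre next to the new ketone.

Step 19
Reactants: 26 2-methyl-2-[(1S,3R)-3-methyl-2-oxo-3-(triethylsilyloxy)cyclopentyl]propanenitrile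
Product: 27 2-methyl-2-[(1S,3R)-3-methyl-2-methylidene-3-(triethylsilyloxy)cyclopentyl]propanenitrile
Conditions: Zn, CH2Br2, TiCl4, THF–CH2Cl2, 0 → 25 °C
Reagents that add atoms: dibromomethane, BrCBr
Why: Takai–Lombardo methylenation with the non-basic zinc–titanium gem-dimetallic reagent converts the hindered, enolisable ketone into the exocyclic alkene without epimerising C20.

Step 20
Reactants: 27 2-methyl-2-[(1S,3R)-3-methyl-2-methylidene-3-(triethylsilyloxy)cyclopentyl]propanenitrile
Product: 29 2-methyl-2-[(1R,2R,3R)-3-methyl-2-(prop-2-en-1-yl)-3-(triethylsilyloxy)cyclopentyl]propanenitrile, via B-alkyl-9-BBN 28 (not isolated)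
Conditions: 9-BBN, THF, 0 → 25 °C; then vinyl bromide, Pd(dppf)Cl2 (5 mol %), aq. K3PO4, DMF, 25 → 50 °C
Reagents that add atoms: 9-borabicyclo[3.3.1]nonane, B1C2CCCC1CCC2 (boron kept only in 28); vinyl bromide, C=CBr
Why: Hydroboration followed by B-alkyl Suzuki–Miyaura coupling: the borane should add to the exocyclic alkene from the face opposite the CMe2CN group and the C23 methyl, so hydrogen enters C19 syn to the silyloxy group and the C18 chain ends cis to the C20 substituent, and coupling with vinyl bromide turns the C18 borane into the allyl group.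

Step 21
Reactants: 29 2-methyl-2-[(1R,2R,3R)-3-methyl-2-(prop-2-en-1-yl)-3-(triethylsilyloxy)cyclopentyl]propanenitrile
Product: 31 2,4-dimethyl-4-[(1R,2R,3R)-3-methyl-2-(prop-2-en-1-yl)-3-(triethylsilyloxy)cyclopentyl]pent-1-en-3-one, via N-lithio ketimine 30 (not isolated)
Conditions: isopropenyllithium (from 2-bromopropene and Li, Et2O), −78 → 0 °C; then aq. citric acid, THF, 25 °C
Reagents that add atoms: 2-bromopropene, CC(Br)=C; lithium, [Li] (kept only in 30); water, O
Why: Addition of an alkenyllithium to a non-enolisable tertiary nitrile stops at the N-lithio ketimine, and mild acid hydrolysis then releases the isopropenyl ketone (ketone synthesis from a nitrile).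

Step 22
Reactants: 31 2,4-dimethyl-4-[(1R,2R,3R)-3-methyl-2-(prop-2-en-1-yl)-3-(triethylsilyloxy)cyclopentyl]pent-1-en-3-one
Product: 32 (1R,3aR,8aR)-1,4,4,6-tetramethyl-1-(triethylsilyloxy)-2,3,3a,4,8,8a-hexahydroazulen-5(1H)-one
Conditions: second-generation Grubbs catalyst RuCl2(=CHPh)(H2IMes)(PCy3) (5 mol %), toluene (5 mM), 80 °C
Reagents that add atoms: none
Why: Ring-closing metathesis between the allyl group and the isopropenyl ketone closes the seven-membered ring as the 2-methyl enone (C14=C16), helped by the gem-dimethyl group and the cis arrangement of the two chains.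

Step 23
Reactants: 20 tert-butyl{[(3R,5aR,6R,7S,9aR)-6-(2-iodoethyl)-2,2,5a,7-tetramethyl-7-(triethylsilyloxy)decahydro-1-benzoxepin-3-yl]oxy}dimethylsilane; 32 (1R,3aR,8aR)-1,4,4,6-tetramethyl-1-(triethylsilyloxy)-2,3,3a,4,8,8a-hexahydroazulen-5(1H)-one
Product: 35 coupled tertiary allylic alcohol (C13 carbinol as both epimers; C12–C13 bond formed; 5-O-tert-butyldimethylsilyl; 23,29-bis-O-triethylsilyl; C14=C16 alkene), via primary alkyllithium 33 (not isolated), via alkylcerium dichloride 34 (not isolated)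
Conditions: 20 (1.2 equiv), t-BuLi (2.4 equiv), Et2O–pentane, −78 °C; CeCl3 (anhydrous), THF, −78 °C; then 32, −78 → −40 °C; aq. NH4Cl
Reagents that add atoms: tert-butyllithium, [Li]C(C)(C)C (lithium kept only in 33); cerium trichloride, Cl[Ce](Cl)Cl (cerium kept only in 34)
Why: Iodine–lithium exchange, transmetalation to cerium and 1,2-addition of the weakly basic organocerium to the hindered enone carbonyl join C12 to C13, and the uncontrolled C13 configuration does not matter because the next step erases it.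

Step 24
Reactants: 35 coupled tertiary allylic alcohol
Product: 36 tris-silylated enone (C16 ketone; C13=C14 alkene; 5-O-tert-butyldimethylsilyl; 23,29-bis-O-triethylsilyl; 5R,8R,10R,19R,20R,23R,29S,34R)
Conditions: pyridinium chlorochromate [C5H5NH][CrO3Cl] (3 equiv), NaOAc, 4 Å MS, CH2Cl2, 25 °C
Reagents that add atoms: none
Why: Dauben–Babler oxidative transposition, in which the chromate ester of the tertiary allylic alcohol shifts by a [3,3] path to C16 and is oxidised there, gives the enone with the tetrasubstituted C13=C14 bond, while the tertiary silyl ethers and the robust secondary silyl ether are not oxidised.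

Step 25
Reactants: 36 tris-silylated enone
Product: 37 triol enone (C5, C23 and C29 hydroxyls free; C16 ketone; C13=C14 alkene)
Conditions: Bu4NF, THF, 25 → 50 °C
Reagents that add atoms: none
Why: Fluoride-mediated cleavage of all three silyl ethers frees the C5, C23 and C29 hydroxyls, and no stereocentre lies α to the enone carbonyl.

Step 26
Reactants: 37 triol enone
Product: 38 C5 acetate of the triol enone (C23 and C29 hydroxyls free; C16 ketone)
Conditions: Ac2O (1.5 equiv), pyridine, DMAP (cat.), CH2Cl2, 0 → 25 °C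
Reagents that add atoms: acetic anhydride, CC(=O)OC(C)=O
Why: DMAP-catalysed acetylation should be selective for C5–OH, the only secondary alcohol, since the two tertiary alcohols do not acylate under these conditions.

Step 27
Reactants: 38 C5 acetate of the triol enone
Product: 39 CNP0157376.1 (target; 5R,8R,10R,16R,19R,20R,23R,29S,34R)
Conditions: (S)-2-methyl-CBS-oxazaborolidine (1 equiv), catecholborane, toluene, −78 → −40 °C; MeOH
Reagents that add atoms: none
Why: Corey–Bakshi–Shibata 1,2-reduction of the enone, with the substituted alkenyl arm as the large group, should give the (16R)-allylic alcohol by reagent control, the ring stereocentres being too remote to override it and the acetate being inert to catecholborane.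

Compound list
1 | 1,4-dioxaspiro[4.5]dec-6-en-8-one | O=C1C=CC2(CC1)OCCO2 | starting material
2 | 7-iodo-1,4-dioxaspiro[4.5]dec-6-en-8-one | O=C1C(I)=CC2(CC1)OCCO2 | intermediate
3 | (8R)-7-iodo-1,4-dioxaspiro[4.5]dec-6-en-8-ol | IC1=CC2(CC[C@H]1O)OCCO2 | intermediate
4 | tert-butyl{[(8R)-7-iodo-1,4-dioxaspiro[4.5]dec-6-en-8-yl]oxy}dimethylsilane | IC1=CC2(CC[C@H]1O[Si](C)(C)C(C)(C)C)OCCO2 | intermediate
5 | tert-butyldimethyl{[(8R)-7-methyl-1,4-dioxaspiro[4.5]dec-6-en-8-yl]oxy}silane | CC1=CC2(CC[C@H]1O[Si](C)(C)C(C)(C)C)OCCO2 | intermediate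
6 | (4R)-4-(tert-butyldimethylsilyloxy)-3-methylcyclohex-2-en-1-one | CC1=CC(=O)CC[C@H]1O[Si](C)(C)C(C)(C)C | intermediate
7 | 5-bromo-2-methylpent-2-ene | CC(C)=CCCBr | starting material
8 | (4-methylpent-3-en-1-yl)magnesium bromide | CC(C)=CCC[Mg]Br | intermediate
9 | tert-butyl bromoacetate | CC(C)(C)OC(=O)CBr | starting material
10 | tert-butyldimethyl{[(1R,2R)-2-methyl-2-(4-methylpent-3-en-1-yl)-4-(trimethylsilyloxy)cyclohex-3-en-1-yl]oxy}silane | CC(C)=CCC[C@]1(C)C=C(O[Si](C)(C)C)CC[C@H]1O[Si](C)(C)C(C)(C)C | intermediate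
11 | lithium (3R,4R)-4-(tert-butyldimethylsilyloxy)-3-methyl-3-(4-methylpent-3-en-1-yl)cyclohex-1-en-1-olate | CC(C)=CCC[C@]1(C)C=C(O[Li])CC[C@H]1O[Si](C)(C)C(C)(C)C | intermediate
12 | tert-butyl 2-[(1R,2R,3R)-3-(tert-butyldimethylsilyloxy)-2-methyl-2-(4-methylpent-3-en-1-yl)-6-oxocyclohexyl]acetate | CC(C)=CCC[C@]1(C)[C@@H](CC(=O)OC(C)(C)C)C(=O)CC[C@H]1O[Si](C)(C)C(C)(C)C | intermediate
13 | tert-butyl 2-[(1R,2R,3R)-3-hydroxy-2-methyl-2-(4-methylpent-3-en-1-yl)-6-oxocyclohexyl]acetate | CC(C)=CCC[C@]1(C)[C@@H](CC(=O)OC(C)(C)C)C(=O)CC[C@H]1O | intermediate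
14 | tert-butyl 2-[(1R,2R,3R)-2-{2-[(2R)-3,3-dimethyloxiran-2-yl]ethyl}-3-hydroxy-2-methyl-6-oxocyclohexyl]acetate | CC1(C)O[C@@H]1CC[C@]2(C)[C@@H](CC(=O)OC(C)(C)C)C(=O)CC[C@H]2O | intermediate
15 | tert-butyl 2-[(3R,5aR,6R,9aR)-3-hydroxy-2,2,5a-trimethyl-7-oxodecahydro-1-benzoxepin-6-yl]acetate | O[C@@H]1CC[C@]2(C)[C@@H](CC(=O)OC(C)(C)C)C(=O)CC[C@H]2OC1(C)C | intermediate
16 | tert-butyl 2-[(3R,5aR,6R,9aR)-3-(tert-butyldimethylsilyloxy)-2,2,5a-trimethyl-7-oxodecahydro-1-benzoxepin-6-yl]acetate | CC(C)(C)[Si](C)(C)O[C@@H]1CC[C@]2(C)[C@@H](CC(=O)OC(C)(C)C)C(=O)CC[C@H]2OC1(C)C | intermediate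
17 | dichlorocerium alkoxide of the C29 carbinol (7-methyl-7-olate of 16 after methyl addition) | CC(C)(C)[Si](C)(C)O[C@@H]1CC[C@]2(C)[C@@H](CC(=O)OC(C)(C)C)[C@@](C)(O[Ce](Cl)Cl)CC[C@H]2OC1(C)C | intermediate
18 | tert-butyl 2-[(3R,5aR,6R,7S,9aR)-3-(tert-butyldimethylsilyloxy)-2,2,5a,7-tetramethyl-7-(triethylsilyloxy)decahydro-1-benzoxepin-6-yl]acetate | CC(C)(C)[Si](C)(C)O[C@@H]1CC[C@]2(C)[C@@H](CC(=O)OC(C)(C)C)[C@@](C)(O[Si](CC)(CC)CC)CC[C@H]2OC1(C)C | intermediate
19 | 2-[(3R,5aR,6R,7S,9aR)-3-(tert-butyldimethylsilyloxy)-2,2,5a,7-tetramethyl-7-(triethylsilyloxy)decahydro-1-benzoxepin-6-yl]ethan-1-ol | CC(C)(C)[Si](C)(C)O[C@@H]1CC[C@]2(C)[C@@H](CCO)[C@@](C)(O[Si](CC)(CC)CC)CC[C@H]2OC1(C)C | intermediate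
20 | tert-butyl{[(3R,5aR,6R,7S,9aR)-6-(2-iodoethyl)-2,2,5a,7-tetramethyl-7-(triethylsilyloxy)decahydro-1-benzoxepin-3-yl]oxy}dimethylsilane | CC(C)(C)[Si](C)(C)O[C@@H]1CC[C@]2(C)[C@@H](CCI)[C@@](C)(O[Si](CC)(CC)CC)CC[C@H]2OC1(C)C | intermediate
21 | (R)-linalool, (3R)-3,7-dimethylocta-1,6-dien-3-ol | C=C[C@](C)(O)CCC=C(C)C | starting material
22 | (1R)-1-methylcyclopent-2-en-1-ol | C[C@@]1(O)CCC=C1 | intermediate
23 | (1S,2R,5S)-2-methyl-6-oxabicyclo[3.1.0]hexan-2-ol (epoxide cis to hydroxyl) | C[C@@]1(O)CC[C@@H]2O[C@H]12 | intermediate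
24 | triethyl{[(1S,2R,5S)-2-methyl-6-oxabicyclo[3.1.0]hexan-2-yl]oxy}silane | C[C@@]1(O[Si](CC)(CC)CC)CC[C@@H]2O[C@H]12 | intermediate
25 | 2-[(1S,2S,3R)-2-hydroxy-3-methyl-3-(triethylsilyloxy)cyclopentyl]-2-methylpropanenitrile | O[C@H]1[C@@H](CC[C@@]1(C)O[Si](CC)(CC)CC)C(C)(C)C#N | intermediate
26 | 2-methyl-2-[(1S,3R)-3-methyl-2-oxo-3-(triethylsilyloxy)cyclopentyl]propanenitrile | O=C1[C@@H](CC[C@@]1(C)O[Si](CC)(CC)CC)C(C)(C)C#N | intermediate
27 | 2-methyl-2-[(1S,3R)-3-methyl-2-methylidene-3-(triethylsilyloxy)cyclopentyl]propanenitrile | C=C1[C@@H](CC[C@@]1(C)O[Si](CC)(CC)CC)C(C)(C)C#N | intermediate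
28 | 2-{(1R,2R,3R)-2-[(9-borabicyclo[3.3.1]nonan-9-yl)methyl]-3-methyl-3-(triethylsilyloxy)cyclopentyl}-2-methylpropanenitrile | C1CC2CCCC(C1)B2C[C@@H]3[C@@H](CC[C@@]3(C)O[Si](CC)(CC)CC)C(C)(C)C#N | intermediate
29 | 2-methyl-2-[(1R,2R,3R)-3-methyl-2-(prop-2-en-1-yl)-3-(triethylsilyloxy)cyclopentyl]propanenitrile | C=CC[C@@H]1[C@@H](CC[C@@]1(C)O[Si](CC)(CC)CC)C(C)(C)C#N | intermediate
30 | N-lithio ketimine of 31 | C=CC[C@@H]1[C@@H](CC[C@@]1(C)O[Si](CC)(CC)CC)C(C)(C)C(=N[Li])C(C)=C | intermediate
31 | 2,4-dimethyl-4-[(1R,2R,3R)-3-methyl-2-(prop-2-en-1-yl)-3-(triethylsilyloxy)cyclopentyl]pent-1-en-3-one | C=CC[C@@H]1[C@@H](CC[C@@]1(C)O[Si](CC)(CC)CC)C(C)(C)C(=O)C(C)=C | intermediate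
32 | (1R,3aR,8aR)-1,4,4,6-tetramethyl-1-(triethylsilyloxy)-2,3,3a,4,8,8a-hexahydroazulen-5(1H)-one | O=C1C(C)=CC[C@@H]2[C@@H](CC[C@@]2(C)O[Si](CC)(CC)CC)C1(C)C | intermediate
33 | primary alkyllithium from 20 (C12–Li) | CC(C)(C)[Si](C)(C)O[C@@H]1CC[C@]2(C)[C@@H](CC[Li])[C@@](C)(O[Si](CC)(CC)CC)CC[C@H]2OC1(C)C | intermediate
34 | alkylcerium dichloride from 33 (C12–CeCl2) | CC(C)(C)[Si](C)(C)O[C@@H]1CC[C@]2(C)[C@@H](CC[Ce](Cl)Cl)[C@@](C)(O[Si](CC)(CC)CC)CC[C@H]2OC1(C)C | intermediate
35 | coupled tertiary allylic alcohol: C13 carbinol (both epimers), C14=C16 alkene, 5-O-tert-butyldimethylsilyl, 23,29-bis-O-triethylsilyl (5R,8R,10R,19R,20R,23R,29S,34R) | CC(C)(C)[Si](C)(C)O[C@@H]1CC[C@]2(C)[C@@H](CCC3(O)C(C)=CC[C@@H]4[C@@H](CC[C@@]4(C)O[Si](CC)(CC)CC)C3(C)C)[C@@](C)(O[Si](CC)(CC)CC)CC[C@H]2OC1(C)C | intermediate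
36 | tris-silylated enone: C16 ketone, C13=C14 alkene, 5-O-tert-butyldimethylsilyl, 23,29-bis-O-triethylsilyl (5R,8R,10R,19R,20R,23R,29S,34R) | CC(C)(C)[Si](C)(C)O[C@@H]1CC[C@]2(C)[C@@H](CCC3=C(C)C(=O)C[C@@H]4[C@@H](CC[C@@]4(C)O[Si](CC)(CC)CC)C3(C)C)[C@@](C)(O[Si](CC)(CC)CC)CC[C@H]2OC1(C)C | intermediate
37 | triol enone: C5, C23, C29 hydroxyls free, C16 ketone, C13=C14 alkene | O[C@@H]1CC[C@]2(C)[C@@H](CCC3=C(C)C(=O)C[C@@H]4[C@@H](CC[C@@]4(C)O)C3(C)C)[C@@](C)(O)CC[C@H]2OC1(C)C | intermediate
38 | C5 acetate of 37 (16-oxo precursor of the target) | CC(=O)O[C@@H]1CC[C@]2(C)[C@@H](CCC3=C(C)C(=O)C[C@@H]4[C@@H](CC[C@@]4(C)O)C3(C)C)[C@@](C)(O)CC[C@H]2OC1(C)C | intermediate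
39 | CNP0157376.1 (5R,8R,10R,16R,19R,20R,23R,29S,34R) | CC(=O)O[C@@H]1CC[C@]2(C)[C@@H](CCC3=C(C)[C@H](O)C[C@@H]4[C@@H](CC[C@@]4(C)O)C3(C)C)[C@@](C)(O)CC[C@H]2OC1(C)C | target

Total step count: 27. Longest linear sequence: 17 steps (steps 1–5, 7–13 and 23–27).

Steps most likely to fail

Step 7. What may go wrong: C-alkylation of the lithium enolate next to quaternary C8 is slow, so proton transfer can move the enolate to C32 and cost regiochemical purity, or conversion may stall. The fallback sets out from 10, isolated by the non-aqueous work-up, and replaces alkylation by an aldol route. Mukaiyama aldol addition of 10 to tert-butyl glyoxylate (BF3·OEt2, CH2Cl2, −78 °C) should give the hydroxy ester F1. Dehydration with the Burgess reagent should give the alkylidene keto ester F2. Conjugate reduction with [(Ph3P)CuH]6 and equilibration with DBU returns to the route at 12.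

Step 9. What may go wrong: the hydroxyl may open the epoxide at the secondary carbon C5 (6-exo mode), giving a tetrahydropyran carbinol, or the Lewis acid may trigger a hydride shift to a ketone. The fallback sets out from 12 and changes the nucleophile from the free alcohol to its silyl ether. Shi epoxidation of 12 under the conditions of step 9 should give the epoxy silyl ether F3. Catalytic t-BuMe2SiOTf with 2,6-di-tert-butylpyridine in MeNO2 at −40 °C silylates the epoxide oxygen, and the weakly nucleophilic silyl ether oxygen should only be able to trap the developed tertiary cation at C36. Loss of the silyl group from the resulting oxonium ion regenerates the silyl triflate and leaves a silyl group on the C5 oxygen, so the route is rejoined at 16 and steps 8–10 are bypassed.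

Step 23. What may go wrong: the bulky organocerium may fail to add to the carbonyl flanked by quaternary C26 and return enone by enolisation, or the alkyllithium may suffer silyl migration before transmetalation. The fallback sets out from 20 and 29 and makes the union at a linear nitrile, leaving the hindered carbonyl addition to a small nucleophile. Alkyllithium 33 (from 20 and t-BuLi) is added to nitrile 29 in Et2O at −78 → 0 °C to give the N-lithio ketimine F4, which aqueous citric acid hydrolyses to the ketone F5. Isopropenyllithium with CeCl3 (THF, −78 °C) should add to F5 to give the dienol F6. Ring-closing metathesis of F6 between the isopropenyl and allyl groups (second-generation Grubbs catalyst RuCl2(=CHPh)(H2IMes)(PCy3), toluene, 80 °C) closes the seven-membered ring and returns to the route at 35.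

Further compounds
F1 | step 7 | tert-butyl 2-[(2R,3R)-3-(tert-butyldimethylsilyloxy)-2-methyl-2-(4-methylpent-3-en-1-yl)-6-oxocyclohexyl]-2-hydroxyacetate (epimers at C10 and the carbinol) | CC(C)=CCC[C@]1(C)C(C(O)C(=O)OC(C)(C)C)C(=O)CC[C@H]1O[Si](C)(C)C(C)(C)C
F2 | step 7 | tert-butyl 2-[(2R,3R)-3-(tert-butyldimethylsilyloxy)-2-methyl-2-(4-methylpent-3-en-1-yl)-6-oxocyclohexylidene]acetate | CC(C)=CCC[C@]1(C)C(=CC(=O)OC(C)(C)C)C(=O)CC[C@H]1O[Si](C)(C)C(C)(C)C
F3 | step 9 | tert-butyl 2-[(1R,2R,3R)-3-(tert-butyldimethylsilyloxy)-2-{2-[(2R)-3,3-dimethyloxiran-2-yl]ethyl}-2-methyl-6-oxocyclohexyl]acetate | CC1(C)O[C@@H]1CC[C@]2(C)[C@@H](CC(=O)OC(C)(C)C)C(=O)CC[C@H]2O[Si](C)(C)C(C)(C)C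
F4 | step 23 | N-lithio ketimine from 33 and 29 (C12–C13 bond formed, C13=N–Li) | CC(C)(C)[Si](C)(C)O[C@@H]1CC[C@]2(C)[C@@H](CCC(=N[Li])C(C)(C)[C@@H]3CC[C@@](C)(O[Si](CC)(CC)CC)[C@@H]3CC=C)[C@@](C)(O[Si](CC)(CC)CC)CC[C@H]2OC1(C)C
F5 | step 23 | C13 ketone carrying the allyl cyclopentane (hydrolysis product of F4) | CC(C)(C)[Si](C)(C)O[C@@H]1CC[C@]2(C)[C@@H](CCC(=O)C(C)(C)[C@@H]3CC[C@@](C)(O[Si](CC)(CC)CC)[C@@H]3CC=C)[C@@](C)(O[Si](CC)(CC)CC)CC[C@H]2OC1(C)C
F6 | step 23 | C13 tertiary carbinol with isopropenyl and allyl groups (both C13 epimers) | CC(C)(C)[Si](C)(C)O[C@@H]1CC[C@]2(C)[C@@H](CCC(O)(C(C)=C)C(C)(C)[C@@H]3CC[C@@](C)(O[Si](CC)(CC)CC)[C@@H]3CC=C)[C@@](C)(O[Si](CC)(CC)CC)CC[C@H]2OC1(C)C
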